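## The problem

Compound 15 is the 9-O-stearate of a lariciresinol-type lignan: a tetrahydrofuran O1–C2–C3–C4–C5 with a guaiacyl ring on C2, the stearoyloxymethyl arm (C9) on C3 and a guaiacylmethyl arm (C7') on C4. Only this one ring has to be made, but it carries three contiguous stereocentres, C2 (S), C3 (R) and C4 (R), with the C2 aryl group trans to the C9 arm and the C9 arm cis to the C7' arm. C2 is the only centre that is easy to make on its own, because it is benzylic and oxygenated. An economical plan therefore fixes C2 first and lets it direct C3 and C4 while the ring closes; the reverse order would need two adjacent carbon stereocentres on an open chain. Three parts of the molecule limit the reagents. The C2–O1 bond is a benzylic ether para to a phenol and is opened by acid (quinone methide formation, epimerisation, Friedel–Crafts closure) and by hydrogenolysis. The primary stearate does not survive hydride, alkoxide or organolithium reagents. The two phenols must be masked by groups that can be removed without touching that ester. The feature that allows a short answer is the pattern around C3–C4: C3 bears an oxygenated methylene and C4 bears a methylene bonded to an arene. This is what a C3 radical leaves behind when it closes 5-exo onto an O1-allyl group, and the C7' radical formed is then ready to be arylated. A single step of that kind would build the ring, two stereocentres and the second aryl group on a substrate that already holds the stearate.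

## Retrosynthesis

**15 ⇒ 14.** The last bonds to be cut are the two phenolic O–acyl bonds, which leads back to the bis(aryl acetate) 14. Aryl acetates are cleaved by amine aminolysis far faster than a primary alkyl ester. Benzyl ethers would instead need hydrogenolysis next to the C2–O1 bond, and electron-donating silyl or alkyl ethers would make the benzylic chemistry upstream prone to ionisation. The skeleton is unchanged; the forward step only has to be chemoselective.

**14 ⇒ 10 + 13.** The C3–C4 and C7'–aryl bonds are cut together. Cutting O1–C2 or O1–C5 instead would leave all three stereocentres to be assembled on an acyclic chain, and cutting C2–C3 calls for aldol-type logic and later redox corrections. The chosen cut removes the ring, two stereocentres and one aryl ring at once. It leaves the acyclic iodide 10, in which only the benzylic centre matters, and the arylzinc iodide 13. The forward reaction must generate a radical at C3, close the ring before the radical is intercepted, transmit the C2 configuration to C3 and C4, arylate the primary C7' radical, and tolerate three ester groups.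

**13 ⇒ 12 ⇒ 11.** The C–Zn bond comes from the C–I bond of 12 by zinc insertion, and the acetate of 12 from the commercial iodophenol 11. Both steps are functional-group operations on a simple arene.

**10 ⇒ 9.** The C–I bond is traced to the secondary hydroxyl of 9 by substitution with inversion. The configuration at this carbon is irrelevant, since it becomes a radical. A direct iodoetherification of the corresponding alkene would be shorter but would deliver racemic 10, so the alcohol route from an enantioenriched precursor is preferred. The iodide is introduced last before the key step because it is the most labile group in the sequence.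

**9 ⇒ 7 + 8.** The ester C–O bond is cut, giving diol 7 and stearoyl chloride 8. Placing the stearate before the key step means that nothing but deacetylation follows ring formation. The forward step must distinguish the primary from the secondary hydroxyl of 7.

**7 ⇒ 5 + 6.** The benzylic C–O bond is cut, giving epoxy alcohol 5 and allyl alcohol 6. Opening an aryl epoxide at its benzylic carbon with inversion sets the one stereocentre that controls the rest. The neighbouring carbinol centre of 7 is stereochemically inert here and makes any benzylic epimer a separable diastereomer before that marker is erased in step 9.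

**5 ⇒ 4.** The two epoxide C–O bonds are cut, giving the (E)-allylic alcohol 4. Titanium–tartrate epoxidation of a cinnamyl-type alcohol is among the most reliable ways to set such a centre, and the electron-withdrawing acetoxy group keeps the aryl epoxide from ionising.

**4 ⇒ 2 ⇒ 1.** The allylic alcohol is traced to the carboxylic acid 2 through acyl chloride 3, and 2 to ferulic acid 1 by phenol acetylation. The acetate that will be removed in the last step is thus installed in the first.

## Roads not taken

Alternative 1: The cut is made at C2–C3 and C4–C7' without forming the ring. The lithium anion of dithiane A1 would add to the β-carbon of menthyloxy butenolide A2 anti to the auxiliary. The lactone enolate would then be alkylated by bromide A3 trans to the new substituent, giving lactone A4 in one pot.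
- Merits: both carbon stereocentres are set under auxiliary control of a kind known to be very high, the intermediates tend to be crystalline, and no radical or sensitive halide is involved. In the security of the C3/C4 relationship this road is better than the chosen one, which relies on the conformational preference of a 5-exo transition state.
- Weak points for 15: A4 is far from the goal. The lactone and acetal must be reduced, the dithiane unmasked and the ketone reduced. O1–C2 must then be closed under acid through a benzylic cation, so that C2 is set last and only by thermodynamic preference. The C9 hydroxyl must be esterified and two benzyl ethers removed by hydrogenolysis beside the C2–O1 bond. Butyllithium and hydride reagents exclude an early stearate.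
- Comparison: against the higher stereochemical certainty of this road, the chosen plan offers a key step that closes the ring, adds the second aryl ring and leaves a single deprotection with the ester already in place.

Alternative 2: The ring is cut at C2–C3 and C4–C5, which takes out the C2–O1–C5 unit as a carbonyl ylide. Acetal A5 would be ionised by Me3SiOTf and desilylated by CsF. The ylide would add across the double bond of butenolide A6 anti to the menthyloxy group, giving the cis-fused lactone A7.
- Merits: the whole ring is made in one step from very simple pieces, earlier than in the chosen plan. The ring fusion guarantees 3,4-cis, and the auxiliary supplies the absolute sense.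
- Weak points for 15: the ylide is unsymmetrical. Its aryl-bearing terminus must bond to the lactone α-carbon C3 and the aryl group must end up exo, and the substrate offers no strong bias for either. Above all the C7' aryl ring is missing. The menthyl acetal carbon must be turned into a benzylic methylene by aryl addition and deoxygenation in the presence of the C2–O1 benzylic ether. The lactone carbonyl must also be reduced to the C9 alcohol before esterification.
- Comparison: the chosen plan also forms two bonds of the target in one step and in addition delivers the second aryl ring in that operation. What it must set against the guaranteed cis fusion is its reliance on a chair-like radical transition state.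

Key step: step 9

Remark on the chemistry (assumption): 13 is drawn as ArZnI although it is formed and used as its LiCl adduct in THF, and the iodide carbon of 10 is drawn as the inversion product although its configuration has no bearing on the outcome.

## Route

Step 1
Reactants: 1 ferulic acid
Product: 2 4-O-acetylferulic acid, (E)-3-(4-acetoxy-3-methoxyphenyl)prop-2-enoic acid
Conditions: Ac2O, pyridine, 0 °C → rt; aqueous work-up
Reagents that add atoms: acetic anhydride, CC(=O)OC(C)=O
Why: Pyridine-catalysed O-acetylation of the phenol (nucleophilic acyl substitution); any mixed anhydride formed at the carboxyl group is hydrolysed on aqueous work-up.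

Step 2
Reactants: 2 4-O-acetylferulic acid
Product: 4 4-O-acetylconiferyl alcohol, 4-[(E)-3-hydroxyprop-1-en-1-yl]-2-methoxyphenyl acetate, via 4-O-acetylferuloyl chloride 3 (not isolated)
Conditions: (COCl)2, cat. DMF, CH2Cl2, 0 °C → rt; evaporate; then NaBH4, EtOAc, 0 °C → rt
Reagents that add atoms: none
Why: Vilsmeier-type activation converts the acid into acyl chloride 3, which NaBH4 reduces by 1,2-hydride delivery (acyl chloride reduction) to the allylic alcohol. In aprotic ethyl acetate at 0 °C the aryl acetate and the conjugated double bond should remain untouched.

Step 3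
Reactants: 4 4-O-acetylconiferyl alcohol
Product: 5 [(2S,3S)-3-(4-acetoxy-3-methoxyphenyl)oxiran-2-yl]methanol
Conditions: Ti(OiPr)4 (cat.), L-(+)-diisopropyl tartrate (cat.), tBuOOH (anhydrous, in decane), 4 Å molecular sieves, CH2Cl2, −20 °C; work-up with aq. citric acid, no hydroxide
Reagents that add atoms: tert-butyl hydroperoxide, CC(C)(C)OO
Why: Sharpless asymmetric epoxidation: with the L-(+)-tartrate ligand the titanium-bound peroxide is delivered to the face of the (E)-allylic alcohol that gives the (2S,3S)-epoxy alcohol, fixing both epoxide carbons. The acetoxy group keeps the arene from assisting epoxide opening, and the hydroxide-free work-up protects the acetate.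

Step 4
Reactants: 5 [(2S,3S)-3-(4-acetoxy-3-methoxyphenyl)oxiran-2-yl]methanol; 6 allyl alcohol
Product: 7 (2S,3R)-3-(4-acetoxy-3-methoxyphenyl)-3-(allyloxy)propane-1,2-diol
Conditions: 6 (excess), BF3·OEt2 (cat.), CH2Cl2, −30 → 0 °C
Reagents that add atoms: none
Why: Lewis acid-catalysed alcoholysis of an aryl epoxide: the alcohol attacks the activated benzylic carbon with inversion (borderline SN2), giving the (3R) ether while C2 keeps its (S) hydroxyl. Any C3 epimer formed by ionisation is a diastereomer of 7 and can be removed at this stage.

Step 5
Reactants: 7 (2S,3R)-3-(4-acetoxy-3-methoxyphenyl)-3-(allyloxy)propane-1,2-diol; 8 stearoyl chloride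
Product: 9 (2S,3R)-3-(4-acetoxy-3-methoxyphenyl)-3-(allyloxy)-2-hydroxypropyl octadecanoate
Conditions: 8 (1.05 equiv), 2,4,6-collidine, CH2Cl2, −40 → 0 °C
Reagents that add atoms: none
Why: Kinetically selective esterification of the less hindered primary hydroxyl with an acyl chloride and a hindered pyridine base at low temperature; no stereocentre is touched.

Step 6
Reactants: 9 (2S,3R)-3-(4-acetoxy-3-methoxyphenyl)-3-(allyloxy)-2-hydroxypropyl octadecanoate
Product: 10 (2R,3R)-3-(4-acetoxy-3-methoxyphenyl)-3-(allyloxy)-2-iodopropyl octadecanoate
Conditions: PPh3, I2, imidazole, toluene, 60 °C, dark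
Reagents that add atoms: iodine, II
Why: Appel-type iodination under Garegg–Samuelsson conditions: the alkoxyphosphonium ion is displaced by iodide with inversion, as is routine for secondary carbinols flanked by oxygenated carbons in carbohydrate chemistry. The configuration of this carbon is of no consequence because it becomes a radical in step 9.

Step 7
Reactants: 11 4-iodo-2-methoxyphenol
Product: 12 4-iodo-2-methoxyphenyl acetate
Conditions: Ac2O, pyridine, CH2Cl2, rt
Reagents that add atoms: acetic anhydride, CC(=O)OC(C)=O
Why: Standard pyridine-mediated acetylation of a phenol.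

Step 8
Reactants: 12 4-iodo-2-methoxyphenyl acetate
Product: 13 (4-acetoxy-3-methoxyphenyl)zinc iodide
Conditions: Zn dust (activated with 1,2-dibromoethane and Me3SiCl), LiCl, THF, 50 °C; titrated and used as solution
Reagents that add atoms: zinc, [Zn]
Why: Direct oxidative insertion of LiCl-activated zinc into the aryl C–I bond (Knochel-type zinc insertion), a process that tolerates ester groups.

Step 9
Reactants: 10 (2R,3R)-3-(4-acetoxy-3-methoxyphenyl)-3-(allyloxy)-2-iodopropyl octadecanoate; 13 (4-acetoxy-3-methoxyphenyl)zinc iodide
Product: 14 [(2S,3R,4R)-2-(4-acetoxy-3-methoxyphenyl)-4-(4-acetoxy-3-methoxybenzyl)tetrahydrofuran-3-yl]methyl octadecanoate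
Conditions: 13 (1.5–2 equiv, THF solution), NiBr2 (cat.), 2,2':6',2''-terpyridine (cat.), NMP, 50 °C
Reagents that add atoms: none
Why: NiBr2 and terpyridine are reduced and transmetalated by 13 to a terpyridine-bound monovalent arylnickel species, which abstracts iodine from C3 of 10 and leaves a secondary C3 radical and a divalent aryl(iodo)nickel complex. The radical closes the tetrahydrofuran ring by 5-exo-trig attack on the internal carbon of the O-allyl group (C3–C4), a 3-oxa-hex-5-enyl closure that is faster than bimolecular capture by the dilute catalyst. The primary C7' radical so formed recombines with the arylnickel complex to a trivalent alkyl(aryl)nickel species, and reductive elimination makes the C7'–aryl bond and returns monovalent nickel, which is re-arylated by 13. The closest known reaction type is the NiBr2/terpyridine-catalysed cyclisation–arylation of β-halo allyl acetals and ethers with arylzinc halides, which covers secondary halides and ester-bearing zinc reagents. C3 and C4 are both set under control of C2 in a chair-like Beckwith–Houk transition state: the C2 aryl group sits pseudo-equatorial, which places the new C4 substituent trans to it, and the substituted radical carbon follows the 1,5-cis preference, which puts the C9 arm cis to C7' and hence trans to the aryl group. The configuration of the C–I carbon is lost in the radical, so either epimer of 10 converges on the same product. The step needs ring closure before capture and tolerance of three ester groups; the first is secured by the intramolecular rate advantage, the second by the low basicity and nucleophilicity of an arylzinc iodide.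

Step 10
Reactants: 14 [(2S,3R,4R)-2-(4-acetoxy-3-methoxyphenyl)-4-(4-acetoxy-3-methoxybenzyl)tetrahydrofuran-3-yl]methyl octadecanoate
Product: 15 [(2S,3R,4R)-2-(4-hydroxy-3-methoxyphenyl)-4-(4-hydroxy-3-methoxybenzyl)tetrahydrofuran-3-yl]methyl octadecanoate
Conditions: pyrrolidine (excess), CH2Cl2, 0 °C → rt
Reagents that add atoms: none
Why: Chemoselective aminolysis: aryl acetates, with a phenoxide leaving group, react with a secondary amine far faster than a primary alkyl ester. Both phenols should therefore be released while the stearate and the three stereocentres stay untouched.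

## Compound list

1 | ferulic acid, (E)-3-(4-hydroxy-3-methoxyphenyl)prop-2-enoic acid | COc1cc(/C=C/C(O)=O)ccc1O | starting material
2 | 4-O-acetylferulic acid, (E)-3-(4-acetoxy-3-methoxyphenyl)prop-2-enoic acid | COc1cc(/C=C/C(O)=O)ccc1OC(C)=O | intermediate
3 | 4-O-acetylferuloyl chloride, (E)-3-(4-acetoxy-3-methoxyphenyl)prop-2-enoyl chloride | COc1cc(/C=C/C(Cl)=O)ccc1OC(C)=O | intermediate (not isolated)
4 | 4-O-acetylconiferyl alcohol, 4-[(E)-3-hydroxyprop-1-en-1-yl]-2-methoxyphenyl acetate | COc1cc(/C=C/CO)ccc1OC(C)=O | intermediate
5 | [(2S,3S)-3-(4-acetoxy-3-methoxyphenyl)oxiran-2-yl]methanol | OC[C@@H]1O[C@H]1c1ccc(OC(C)=O)c(OC)c1 | intermediate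
6 | allyl alcohol (prop-2-en-1-ol) | C=CCO | starting material
7 | (2S,3R)-3-(4-acetoxy-3-methoxyphenyl)-3-(allyloxy)propane-1,2-diol | OC[C@H](O)[C@H](OCC=C)c1ccc(OC(C)=O)c(OC)c1 | intermediate
8 | stearoyl chloride (octadecanoyl chloride) | CCCCCCCCCCCCCCCCCC(=O)Cl | starting material
9 | (2S,3R)-3-(4-acetoxy-3-methoxyphenyl)-3-(allyloxy)-2-hydroxypropyl octadecanoate | CCCCCCCCCCCCCCCCCC(=O)OC[C@H](O)[C@H](OCC=C)c1ccc(OC(C)=O)c(OC)c1 | intermediate
10 | (2R,3R)-3-(4-acetoxy-3-methoxyphenyl)-3-(allyloxy)-2-iodopropyl octadecanoate | CCCCCCCCCCCCCCCCCC(=O)OC[C@@H](I)[C@H](OCC=C)c1ccc(OC(C)=O)c(OC)c1 | intermediate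
11 | 4-iodo-2-methoxyphenol | COc1cc(I)ccc1O | starting material
12 | 4-iodo-2-methoxyphenyl acetate | COc1cc(I)ccc1OC(C)=O | intermediate
13 | (4-acetoxy-3-methoxyphenyl)zinc iodide | CC(=O)Oc1ccc([Zn]I)cc1OC | intermediate
14 | [(2S,3R,4R)-2-(4-acetoxy-3-methoxyphenyl)-4-(4-acetoxy-3-methoxybenzyl)tetrahydrofuran-3-yl]methyl octadecanoate | CCCCCCCCCCCCCCCCCC(=O)OC[C@H]1[C@@H](Cc2ccc(OC(C)=O)c(OC)c2)CO[C@@H]1c1ccc(OC(C)=O)c(OC)c1 | intermediate
15 | [(2S,3R,4R)-2-(4-hydroxy-3-methoxyphenyl)-4-(4-hydroxy-3-methoxybenzyl)tetrahydrofuran-3-yl]methyl octadecanoate (CNP0168412.1) | CCCCCCCCCCCCCCCCCC(=O)OC[C@H]1[C@@H](Cc2ccc(O)c(OC)c2)CO[C@@H]1c1ccc(O)c(OC)c1 | target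

## Step count and least certain steps

Total: 10 steps. Longest linear sequence: 8 steps (steps 1–6, 9 and 10, from ferulic acid 1). The arylzinc branch (steps 7 and 8) is 2 steps.

**Step 9 (key step).** The C3 radical may be intercepted by nickel before it cyclises, leading to direct arylation at C3 or to β-elimination of the allyloxy or acyloxy group from an alkylmetal species. Facial discrimination in the 5-exo closure may also be insufficient, so that 3,4-trans material accompanies the product, and the arylzinc reagent may homocouple. A fallback gives up the arylation half of the cascade and brings the second aryl ring in with the alkene. It sets out from 5 and 4 and comes back at 14.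
- Epoxide 5 would be opened with the cinnamyl-type alcohol 4 in place of 6, under the same acid catalysis, to give (2S,3R)-3-(4-acetoxy-3-methoxyphenyl)-3-{[(E)-3-(4-acetoxy-3-methoxyphenyl)prop-2-en-1-yl]oxy}propane-1,2-diol F1.
- F1 would be acylated with 8 as in step 5 to (2S,3R)-3-(4-acetoxy-3-methoxyphenyl)-3-{[(E)-3-(4-acetoxy-3-methoxyphenyl)prop-2-en-1-yl]oxy}-2-hydroxypropyl octadecanoate F2.
- F2 would be iodinated as in step 6 to (2R,3R)-3-(4-acetoxy-3-methoxyphenyl)-3-{[(E)-3-(4-acetoxy-3-methoxyphenyl)prop-2-en-1-yl]oxy}-2-iodopropyl octadecanoate F3.
- Reductive radical cyclisation of F3 with Bu3SnH and AIBN in benzene at 80 °C would close the same C3–C4 bond 5-exo onto the styrene terminus. The benzylic C7' radical is quenched by hydrogen transfer, and the product is 14.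

**Step 6.** Substitution at a carbinol flanked by two oxygenated carbons is slow. This leaves time for participation of the stearate carbonyl (acyl migration with delivery of iodide to the primary carbon), for elimination, and for aminolysis of the aryl acetate by imidazole. A fallback removes the participating ester from the substitution. It sets out from 7 and comes back at 10.
- The primary hydroxyl of 7 would be silylated (TBSCl, imidazole, CH2Cl2, 0 °C) to (2S,3R)-3-(4-acetoxy-3-methoxyphenyl)-3-(allyloxy)-1-(tert-butyldimethylsilyloxy)propan-2-ol F4.
- F4 would be iodinated as in step 6 to the (2R,3R)-configured silyl ether iodide, 4-[(1R,2R)-1-(allyloxy)-3-(tert-butyldimethylsilyloxy)-2-iodopropyl]-2-methoxyphenyl acetate F5.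
- F5 would be desilylated with HF·pyridine in THF to (2R,3R)-3-(4-acetoxy-3-methoxyphenyl)-3-(allyloxy)-2-iodopropan-1-ol F6.
- F6 would be esterified with 8 and pyridine at 0 °C to give 10.

**Step 4.** The activated epoxide may partly ionise at the benzylic carbon, with loss of stereospecificity. It may also rearrange to a carbonyl compound (Meinwald pathway), or be attacked by the free primary hydroxyl of a second molecule. A fallback reverses the order of acylation and opening. It sets out from 5 and comes back at 9.
- 5 would first be esterified with 8 (pyridine, CH2Cl2, 0 °C) to [(2S,3S)-3-(4-acetoxy-3-methoxyphenyl)oxiran-2-yl]methyl octadecanoate F9. F9 has no hydroxyl to chelate the Lewis acid or to act as a competing nucleophile.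
- F9 would then be opened at the benzylic carbon with 6 under acid catalysis. This gives 9 directly and makes the selective monoacylation of step 5 unnecessary.

**Step 3.** Titanium-mediated acetyl transfer from the aryl acetate, or Lewis acid-induced opening of the aryl epoxide during reaction and work-up, may erode yield and enantiomeric purity. A fallback replaces the metal-based epoxidation by iminium organocatalysis. It sets out from 4 and comes back at 5.
- 4 would be oxidised with MnO2 in CH2Cl2 to (E)-3-(4-acetoxy-3-methoxyphenyl)prop-2-enal F7.
- F7 would be epoxidised with aqueous H2O2 and the diarylprolinol silyl ether enantiomer that gives the (2R,3S)-epoxy aldehyde, expected to be the (R)-configured catalyst. The product is (2R,3S)-3-(4-acetoxy-3-methoxyphenyl)oxirane-2-carbaldehyde F8.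
- F8 would be reduced in the same flask with NaBH4 at 0 °C to 5.

**Step 10.** Deacetylation may stop at the monoacetate, or the stearate may be lost through slow aminolysis when the reaction is pushed. A fallback removes all three acyl groups and reinstalls the stearate selectively. It sets out from 14 and comes back at 15.
- Methanolysis of 14 with K2CO3 in MeOH would give [(2S,3R,4R)-2-(4-hydroxy-3-methoxyphenyl)-4-(4-hydroxy-3-methoxybenzyl)tetrahydrofuran-3-yl]methanol F10.
- The primary aliphatic hydroxyl of F10 would then be acylated in preference to the phenols with vinyl stearate and immobilised Candida antarctica lipase B in 2-methylbutan-2-ol at 50 °C, giving 15.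

## Further compounds

F1 | step 9 | (2S,3R)-3-(4-acetoxy-3-methoxyphenyl)-3-{[(E)-3-(4-acetoxy-3-methoxyphenyl)prop-2-en-1-yl]oxy}propane-1,2-diol | OC[C@H](O)[C@H](OC/C=C/c1ccc(OC(C)=O)c(OC)c1)c1ccc(OC(C)=O)c(OC)c1
F2 | step 9 | (2S,3R)-3-(4-acetoxy-3-methoxyphenyl)-3-{[(E)-3-(4-acetoxy-3-methoxyphenyl)prop-2-en-1-yl]oxy}-2-hydroxypropyl octadecanoate | CCCCCCCCCCCCCCCCCC(=O)OC[C@H](O)[C@H](OC/C=C/c1ccc(OC(C)=O)c(OC)c1)c1ccc(OC(C)=O)c(OC)c1
F3 | step 9 | (2R,3R)-3-(4-acetoxy-3-methoxyphenyl)-3-{[(E)-3-(4-acetoxy-3-methoxyphenyl)prop-2-en-1-yl]oxy}-2-iodopropyl octadecanoate | CCCCCCCCCCCCCCCCCC(=O)OC[C@@H](I)[C@H](OC/C=C/c1ccc(OC(C)=O)c(OC)c1)c1ccc(OC(C)=O)c(OC)c1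
F4 | step 6 | (2S,3R)-3-(4-acetoxy-3-methoxyphenyl)-3-(allyloxy)-1-(tert-butyldimethylsilyloxy)propan-2-ol | CC(C)(C)[Si](C)(C)OC[C@H](O)[C@H](OCC=C)c1ccc(OC(C)=O)c(OC)c1
F5 | step 6 | 4-[(1R,2R)-1-(allyloxy)-3-(tert-butyldimethylsilyloxy)-2-iodopropyl]-2-methoxyphenyl acetate | CC(C)(C)[Si](C)(C)OC[C@@H](I)[C@H](OCC=C)c1ccc(OC(C)=O)c(OC)c1
F6 | step 6 | (2R,3R)-3-(4-acetoxy-3-methoxyphenyl)-3-(allyloxy)-2-iodopropan-1-ol | OC[C@@H](I)[C@H](OCC=C)c1ccc(OC(C)=O)c(OC)c1
F7 | step 3 | (E)-3-(4-acetoxy-3-methoxyphenyl)prop-2-enal | COc1cc(/C=C/C=O)ccc1OC(C)=O
F8 | step 3 | (2R,3S)-3-(4-acetoxy-3-methoxyphenyl)oxirane-2-carbaldehyde | O=C[C@@H]1O[C@H]1c1ccc(OC(C)=O)c(OC)c1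
F9 | step 4 | [(2S,3S)-3-(4-acetoxy-3-methoxyphenyl)oxiran-2-yl]methyl octadecanoate | CCCCCCCCCCCCCCCCCC(=O)OC[C@@H]1O[C@H]1c1ccc(OC(C)=O)c(OC)c1
F10 | step 10 | [(2S,3R,4R)-2-(4-hydroxy-3-methoxyphenyl)-4-(4-hydroxy-3-methoxybenzyl)tetrahydrofuran-3-yl]methanol | OC[C@H]1[C@@H](Cc2ccc(O)c(OC)c2)CO[C@@H]1c1ccc(O)c(OC)c1
A1 | alternative 1 | 2-(4-benzyloxy-3-methoxyphenyl)-1,3-dithiane | COc1cc(C2SCCCS2)ccc1OCc1ccccc1
A2 | alternative 1 | (5R)-5-[(1R,2S,5R)-menthyloxy]furan-2(5H)-one | O=C1O[C@@H](O[C@@H]2C[C@H](C)CC[C@H]2C(C)C)C=C1
A3 | alternative 1 | 4-(benzyloxy)-3-methoxybenzyl bromide | COc1cc(CBr)ccc1OCc1ccccc1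
A4 | alternative 1 | trans,trans-3-(4-benzyloxy-3-methoxybenzyl)-4-[2-(4-benzyloxy-3-methoxyphenyl)-1,3-dithian-2-yl]-5-[(1R,2S,5R)-menthyloxy]dihydrofuran-2(3H)-one | O=C1O[C@@H](O[C@@H]2C[C@H](C)CC[C@H]2C(C)C)[C@H](C2(c3ccc(OCc4ccccc4)c(OC)c3)SCCCS2)[C@H]1Cc1ccc(OCc2ccccc2)c(OC)c1
A5 | alternative 2 | 4-benzyloxy-3-methoxybenzaldehyde bis[(trimethylsilyl)methyl] acetal | COc1cc(C(OC[Si](C)(C)C)OC[Si](C)(C)C)ccc1OCc1ccccc1
A6 | alternative 2 | (5S)-5-[(1S,2R,5S)-menthyloxy]furan-2(5H)-one | O=C1O[C@H](O[C@H]2C[C@@H](C)CC[C@@H]2C(C)C)C=C1
A7 | alternative 2 | cis-fused 6-(4-benzyloxy-3-methoxyphenyl)-4-[(1S,2R,5S)-menthyloxy]-3,7-dioxabicyclo[3.3.0]octan-2-one | O=C1O[C@H](O[C@H]2C[C@@H](C)CC[C@@H]2C(C)C)[C@H]2CO[C@H](c3ccc(OCc4ccccc4)c(OC)c3)[C@@H]12
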